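**Retrosynthetic overview** (prostanoid numbering for the target: C1 = ester carbon, ring = C8–C12)
1. C6–C7 is made last: Stille coupling of the Z-enol triflate 16 (ring C8=C7–OTf) with the E-alkenylstannane 18 should give the 7Z,5E-dienylidene arm with retention at both carbons.
2. 16 comes from the C8-formyl ketone 14 (chelated Z-enol), which comes from a CH2OSi arm on C8; the C12 acetate comes from the tertiary carbinol.
3. The only ring, the cyclopentenone, is closed by forming the C8–C12 bond in an enantioselective oxa-Piancatelli rearrangement of furylcarbinol 8, which sets C12 and delivers the bromoenone in the same operation.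
4. Enabling feature: ring atoms C9(=O)–C10(Br)=C11–C12(–O) are a 1,4-dioxygenated but-2-ene unit, i.e. C2–C5 of a 3-bromofuran in disguise (furan O becomes the C9 ketone, water gives C12–OH), and C8 is the furfuryl carbinol carbon.
5. 8 is assembled from 3-bromofuran by two lithiations: C2 (next to Br) onto aldehyde 2, then C5 onto (Z)-octenyl bromide 6.

Key step: step 4

Assumption: the absolute sense of induction of the chiral acid in step 4 cannot be predicted with certainty; the (R)-catalyst is written, and its mirror image is used instead if the first run shows the opposite sense.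

**Step 1**
Reactants: 1 3-bromofuran; 2 2-[(tert-butyldiphenylsilyl)oxy]acetaldehyde
Product: 4 rac-1-(3-bromofuran-2-yl)-2-[(tert-butyldiphenylsilyl)oxy]ethan-1-ol, via 3-bromo-2-lithiofuran 3 (not isolated)
Conditions: LDA (1.05 equiv), THF, −78 °C; then 2, −78 °C; H2O
Reagents that add atoms: none
Why: LDA deprotonates 3-bromofuran only at C2, the position between the ring oxygen and bromine (directed ortho-lithiation, no halogen–metal exchange with an amide base), and the furyllithium adds 1,2 to the aldehyde; the carbinol centre forms racemic, which does not matter because step 4 ionises it.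

**Step 2**
Reactants: 5 (2Z)-oct-2-en-1-ol
Product: 6 (2Z)-1-bromooct-2-ene
Conditions: CBr4, PPh3, CH2Cl2, 0 °C
Reagents that add atoms: tetrabromomethane BrC(Br)(Br)Br
Why: The Appel reaction replaces the primary allylic hydroxyl by bromide through SN2 attack on the alkoxyphosphonium ion at 0 °C, which should leave the Z-alkene in place and untransposed.

**Step 3**
Reactants: 4 rac-1-(3-bromofuran-2-yl)-2-[(tert-butyldiphenylsilyl)oxy]ethan-1-ol; 6 (2Z)-1-bromooct-2-ene
Product: 8 rac-1-{3-bromo-5-[(2Z)-oct-2-en-1-yl]furan-2-yl}-2-[(tert-butyldiphenylsilyl)oxy]ethan-1-ol, via dilithio derivative 7 (not isolated)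
Conditions: LDA (2.2 equiv), THF, −78 → −40 °C; then 6 (1.2 equiv), −78 → 0 °C; H2O
Reagents that add atoms: none
Why: After the hydroxyl proton, the second equivalent of LDA removes the one remaining α-proton of the furan (C5–H), and the 5-furyllithium is alkylated by the primary allylic bromide at its CH2 carbon (SN2 alkylation of a heteroaryllithium) with the Z-alkene untouched.

**Step 4**
Reactants: 8 rac-1-{3-bromo-5-[(2Z)-oct-2-en-1-yl]furan-2-yl}-2-[(tert-butyldiphenylsilyl)oxy]ethan-1-ol
Product: 11 (4S,5S)-2-bromo-5-{[(tert-butyldiphenylsilyl)oxy]methyl}-4-hydroxy-4-[(2Z)-oct-2-en-1-yl]cyclopent-2-en-1-one, via dihydrofuranol hemiketal 9 (not isolated), via ring-opened dienol 10 (not isolated)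
Conditions: (R)-3,3′-bis(2,4,6-triisopropylphenyl)-1,1′-binaphthalene-2,2′-diyl N-(trifluoromethylsulfonyl)phosphoramide (10 mol%), H2O (3 equiv), CHCl3, 40 °C
Reagents that add atoms: water O
Why: Proposed new method: the chiral acid ionises the furfuryl alcohol, water adds to the octenyl-bearing furan carbon to give hemiketal 9, ring opening gives the dienol-enone 10, and its O-protonated form, a 1,4-dihydroxypentadienyl cation, closes between the former carbinol carbon and the former furan C5 (ring C5–C4 of 11, prostanoid C8–C12). The closest known reaction types are the oxa-Piancatelli rearrangement of 5-alkyl-2-furylcarbinols with achiral Lewis or Brønsted acids in water and the chiral phosphoric acid-catalysed enantioselective aza-Piancatelli rearrangement, in which the same type of cation closes under control of its chiral counter-anion; what is new is the combination of water as nucleophile with a chiral anion on an alkyl carbinol. The cyclopentenone, the only ring of the target, closes by thermal conrotatory 4π electrocyclisation of the pentadienyl cation, so the geometric restriction on the corresponding enolate aldol closure does not apply; the furan oxygen ends as the ketone and the water oxygen as the tertiary hydroxyl. The configuration at ring C4 is fixed by the sense of conrotation, which the phosphoramide anion should select because it is hydrogen-bonded to both O–H groups of the cation (torquoselectivity by ion pairing); ring C5 follows from it, since conrotation should place 4-OH and 5-CH2OSi trans, and C5 is made trigonal later. The step needs water to attack the substituted furan carbon and not the carbinol carbon, which is secured because the latter attack only returns 8 while the 5-alkyl group stabilises the oxocarbenium centre; it also needs the skipped Z-alkene, the silyl ether and the C–Br bond to survive, which a weak acid at 40 °C should allow. The bromine on furan C3 ends on the α-carbon of the enone, so no later bromination in the presence of other alkenes is needed.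

**Step 5**
Reactants: 11 (4S,5S)-2-bromo-5-{[(tert-butyldiphenylsilyl)oxy]methyl}-4-hydroxy-4-[(2Z)-oct-2-en-1-yl]cyclopent-2-en-1-one
Product: 12 (1S,5S)-3-bromo-5-{[(tert-butyldiphenylsilyl)oxy]methyl}-1-[(2Z)-oct-2-en-1-yl]-4-oxocyclopent-2-en-1-yl acetate
Conditions: Ac2O (3 equiv), Sc(OTf)3 (2 mol%), MeCN, −20 °C
Reagents that add atoms: acetic anhydride CC(=O)OC(C)=O
Why: Sc(OTf)3-catalysed acylation with Ac2O esterifies hindered tertiary alcohols under non-basic conditions, which avoids the base-induced retro-aldol opening of the β-hydroxy ketone that would racemise the carbinol carbon; the configuration is unchanged.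

**Step 6**
Reactants: 12 (1S,5S)-3-bromo-5-{[(tert-butyldiphenylsilyl)oxy]methyl}-1-[(2Z)-oct-2-en-1-yl]-4-oxocyclopent-2-en-1-yl acetate
Product: 13 (1S,5S)-3-bromo-5-(hydroxymethyl)-1-[(2Z)-oct-2-en-1-yl]-4-oxocyclopent-2-en-1-yl acetate
Conditions: HF·pyridine, THF–pyridine, 0 °C; used at once in step 7
Reagents that add atoms: none
Why: Fluoride cleaves the Si–O bond of the primary silyl ether (desilylation), and the weakly acidic, pyridine-buffered medium should keep the tertiary acetate from migrating to the new primary hydroxyl and the β-acetoxy ketone from eliminating.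

**Step 7**
Reactants: 13 (1S,5S)-3-bromo-5-(hydroxymethyl)-1-[(2Z)-oct-2-en-1-yl]-4-oxocyclopent-2-en-1-yl acetate
Product: 14 (1R,5Z)-3-bromo-5-(hydroxymethylidene)-1-[(2Z)-oct-2-en-1-yl]-4-oxocyclopent-2-en-1-yl acetate
Conditions: Dess–Martin periodinane (1.1 equiv), CH2Cl2, 0 °C
Reagents that add atoms: none
Why: Dess–Martin oxidation of the primary alcohol gives the 1,3-keto aldehyde, which should rest as its intramolecularly hydrogen-bonded Z-enol, so the ring C5 stereocentre is erased on purpose while the acetoxy carbon is untouched (its descriptor changes to R only through the priority rules).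

**Step 8**
Reactants: 14 (1R,5Z)-3-bromo-5-(hydroxymethylidene)-1-[(2Z)-oct-2-en-1-yl]-4-oxocyclopent-2-en-1-yl acetate
Product: 16 (1R,5Z)-3-bromo-1-[(2Z)-oct-2-en-1-yl]-4-oxo-5-({[(trifluoromethyl)sulfonyl]oxy}methylidene)cyclopent-2-en-1-yl acetate, via lithium enolate 15 (not isolated)
Conditions: LiN(SiMe3)2 (1.05 equiv), Et2O, −78 °C; then Tf2O (1.1 equiv), −78 °C
Reagents that add atoms: trifluoromethanesulfonic anhydride O=S(=O)(OS(=O)(=O)C(F)(F)F)C(F)(F)F
Why: The lithium enolate of the 1,3-keto aldehyde is a U-shaped chelate, and O-sulfonylation at the less hindered, formyl-derived oxygen (enol triflate formation) should fix the triflate cis to the ring ketone, i.e. the Z-enol triflate that carries the later 7Z geometry.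

**Step 9**
Reactants: 17 methyl hex-5-ynoate
Product: 18 methyl (5E)-6-(tributylstannyl)hex-5-enoate
Conditions: Bu3SnH (1.1 equiv), Pd2(dba)3 (0.5 mol%), PCy3 (2 mol%), CH2Cl2, 0 °C
Reagents that add atoms: tributyltin hydride CCCC[SnH](CCCC)CCCC
Why: Palladium-catalysed hydrostannation adds H and SnBu3 syn across the terminal alkyne, and the bulky PCy3 ligand directs tin to the terminal carbon, which should give the E-alkenylstannane.

**Step 10**
Reactants: 16 (1R,5Z)-3-bromo-1-[(2Z)-oct-2-en-1-yl]-4-oxo-5-({[(trifluoromethyl)sulfonyl]oxy}methylidene)cyclopent-2-en-1-yl acetate; 18 methyl (5E)-6-(tributylstannyl)hex-5-enoate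
Product: 19 methyl (5E,7Z,12R,14Z)-12-acetoxy-10-bromo-9-oxoprosta-5,7,10,14-tetraen-1-oate
Conditions: Pd2(dba)3 (2.5 mol%), AsPh3 (20 mol%), CuI (10 mol%), NMP, 23 °C, dark
Reagents that add atoms: none
Why: Stille coupling proceeds with retention at both alkenyl carbons, so the Z-triflate and the E-stannane should give the 7Z,5E-diene; the vinylogous acyl triflate should add to zerovalent palladium at room temperature much faster than the C–Br bond or the tertiary allylic acetate, and AsPh3 with CuI speeds up transmetalation so that the alkenylpalladium has little time to isomerise.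

**Compound list**
1 | 3-bromofuran | Brc1ccoc1 | starting material
2 | 2-[(tert-butyldiphenylsilyl)oxy]acetaldehyde | O=CCO[Si](c1ccccc1)(c1ccccc1)C(C)(C)C | starting material
3 | 3-bromo-2-lithiofuran | [Li]c1occc1Br | intermediate
4 | rac-1-(3-bromofuran-2-yl)-2-[(tert-butyldiphenylsilyl)oxy]ethan-1-ol | OC(CO[Si](c1ccccc1)(c1ccccc1)C(C)(C)C)c1occc1Br | intermediate
5 | (2Z)-oct-2-en-1-ol | CCCCC/C=C\CO | starting material
6 | (2Z)-1-bromooct-2-ene | CCCCC/C=C\CBr | intermediate
7 | O,C5-dilithio derivative of 4 (lithium alkoxide, 5-lithiofuran) | [Li]OC(CO[Si](c1ccccc1)(c1ccccc1)C(C)(C)C)c1oc([Li])cc1Br | intermediate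
8 | rac-1-{3-bromo-5-[(2Z)-oct-2-en-1-yl]furan-2-yl}-2-[(tert-butyldiphenylsilyl)oxy]ethan-1-ol | OC(CO[Si](c1ccccc1)(c1ccccc1)C(C)(C)C)c1oc(C/C=C\CCCCC)cc1Br | intermediate
9 | 4-bromo-5-{2-[(tert-butyldiphenylsilyl)oxy]ethylidene}-2-[(2Z)-oct-2-en-1-yl]-2,5-dihydrofuran-2-ol (hemiketal, racemic, ylidene geometry open) | CCCCC/C=C\CC1(O)C=C(Br)C(=CCO[Si](c2ccccc2)(c2ccccc2)C(C)(C)C)O1 | intermediate
10 | (4E,8Z)-4-bromo-1-[(tert-butyldiphenylsilyl)oxy]-3-hydroxytetradeca-2,4,8-trien-6-one (C3 and C6 cis on the 4,5-double bond; enol geometry open) | CCCCC/C=C\CC(=O)/C=C(Br)\C(O)=CCO[Si](c1ccccc1)(c1ccccc1)C(C)(C)C | intermediate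
11 | (4S,5S)-2-bromo-5-{[(tert-butyldiphenylsilyl)oxy]methyl}-4-hydroxy-4-[(2Z)-oct-2-en-1-yl]cyclopent-2-en-1-one (OH and CH2OSi trans) | CCCCC/C=C\C[C@@]1(O)C=C(Br)C(=O)[C@H]1CO[Si](c2ccccc2)(c2ccccc2)C(C)(C)C | intermediate
12 | (1S,5S)-3-bromo-5-{[(tert-butyldiphenylsilyl)oxy]methyl}-1-[(2Z)-oct-2-en-1-yl]-4-oxocyclopent-2-en-1-yl acetate | CCCCC/C=C\C[C@@]1(OC(C)=O)C=C(Br)C(=O)[C@H]1CO[Si](c2ccccc2)(c2ccccc2)C(C)(C)C | intermediate
13 | (1S,5S)-3-bromo-5-(hydroxymethyl)-1-[(2Z)-oct-2-en-1-yl]-4-oxocyclopent-2-en-1-yl acetate | CCCCC/C=C\C[C@@]1(OC(C)=O)C=C(Br)C(=O)[C@H]1CO | intermediate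
14 | (1R,5Z)-3-bromo-5-(hydroxymethylidene)-1-[(2Z)-oct-2-en-1-yl]-4-oxocyclopent-2-en-1-yl acetate | CCCCC/C=C\C[C@@]1(OC(C)=O)C=C(Br)C(=O)/C1=C\O | intermediate
15 | lithium enolate of 14 | CCCCC/C=C\C[C@@]1(OC(C)=O)C=C(Br)C(=O)/C1=C\O[Li] | intermediate
16 | (1R,5Z)-3-bromo-1-[(2Z)-oct-2-en-1-yl]-4-oxo-5-({[(trifluoromethyl)sulfonyl]oxy}methylidene)cyclopent-2-en-1-yl acetate | CCCCC/C=C\C[C@@]1(OC(C)=O)C=C(Br)C(=O)/C1=C\OS(=O)(=O)C(F)(F)F | intermediate
17 | methyl hex-5-ynoate | COC(=O)CCCC#C | starting material
18 | methyl (5E)-6-(tributylstannyl)hex-5-enoate | COC(=O)CCC/C=C/[Sn](CCCC)(CCCC)CCCC | intermediate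
19 | methyl (5E,7Z,12R,14Z)-12-acetoxy-10-bromo-9-oxoprosta-5,7,10,14-tetraen-1-oate | CCCCC/C=C\C[C@@]1(OC(C)=O)C=C(Br)C(=O)/C1=C\C=C\CCCC(=O)OC | target

**Step count**
Total step count: 10. Longest linear sequence: 8 steps (steps 1, 3, 4, 5, 6, 7, 8 and 10, from 3-bromofuran).

**Steps most likely to fail**

1. Step 4 (proposed new method). Ionisation of the carbinol may be too slow with a weak chiral acid, since bromine and the β-silyloxy group both disfavour the cation. A 1,2-hydride shift towards the silyloxy-bearing carbon may divert the cation. The ion pair may also give poor helical (facial) selectivity in the ring closure. The fallback uses known chemistry, sets out from 8 and returns at 13. 8 is rearranged without chiral control under the classical conditions for 5-alkyl-2-furylcarbinols (ZnCl2, dioxane–H2O, 80 °C) to racemic trans-2-bromo-5-{[(tert-butyldiphenylsilyl)oxy]methyl}-4-hydroxy-4-[(2Z)-oct-2-en-1-yl]cyclopent-2-en-1-one F1. Acetylation as in step 5 should give the racemic acetate F2, and desilylation as in step 6 the racemic primary alcohol F3. Kinetic resolution of the primary alcohol by enzymatic transesterification (lipase from Burkholderia cepacia, vinyl acetate, tert-butyl methyl ether, 30 °C; enzyme chosen by screening) is expected to acetylate one enantiomer, here taken as (1R,5R), to the diacetate (1R,5R)-5-(acetoxymethyl)-3-bromo-1-[(2Z)-oct-2-en-1-yl]-4-oxocyclopent-2-en-1-yl acetate F4. The unreacted (1S,5S)-alcohol is 13 and is separated by chromatography.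

2. Step 3. The second deprotonation takes place next to an alkoxide and at a position not flanked by bromine, so it may be incomplete. Bromine may migrate around the ring on warming (halogen dance). The silyl group may shift from the primary oxygen to the alkoxide. The furyllithium may attack the allylic bromide at the alkene terminus (SN2′). The fallback sets out from 1 and returns at 8, with the alkylation done before any alkoxide is present and the aldehyde added last. 1 is lithiated at C2 as in step 1 and silylated (LDA, Me3SiCl, THF, −78 °C) to 3-bromo-2-(trimethylsilyl)furan F5. Its only remaining α-position is deprotonated (LDA, THF, −78 °C) and alkylated with 6 to 3-bromo-5-[(2Z)-oct-2-en-1-yl]-2-(trimethylsilyl)furan F6. Bu4NF in THF removes the blocking group to give 4-bromo-2-[(2Z)-oct-2-en-1-yl]furan F7. LDA then deprotonates the position between oxygen and bromine, the same easy lithiation as in step 1, and addition to 2 should give 8.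

3. Step 10. Zerovalent palladium may insert into the C–Br bond of the bromoenone or ionise the tertiary allylic acetate in competition with the triflate. The β-acyl alkenylpalladium intermediate, or the product through reversible addition of a ligand, may lose the 7Z geometry. The fallback sets out from 16 and 18 and returns at 19 without palladium. Copper thiophene-2-carboxylate (CuO2C–C4H3S, 1.5 equiv) in NMP at 0 °C converts 18 by tin-to-copper exchange into the alkenylcopper methyl (5E)-6-cupriohex-5-enoate F8. F8 should replace the triflate of 16 by conjugate addition–elimination at the exocyclic carbon with retention of both double-bond geometries, a path that needs no oxidative addition and so should leave the C–Br bond and the acetate alone.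

**Further compounds**
F1 | step 4 | racemic trans-2-bromo-5-{[(tert-butyldiphenylsilyl)oxy]methyl}-4-hydroxy-4-[(2Z)-oct-2-en-1-yl]cyclopent-2-en-1-one | CCCCC/C=C\CC1(O)C=C(Br)C(=O)C1CO[Si](c2ccccc2)(c2ccccc2)C(C)(C)C
F2 | step 4 | racemic trans-3-bromo-5-{[(tert-butyldiphenylsilyl)oxy]methyl}-1-[(2Z)-oct-2-en-1-yl]-4-oxocyclopent-2-en-1-yl acetate | CCCCC/C=C\CC1(OC(C)=O)C=C(Br)C(=O)C1CO[Si](c2ccccc2)(c2ccccc2)C(C)(C)C
F3 | step 4 | racemic trans-3-bromo-5-(hydroxymethyl)-1-[(2Z)-oct-2-en-1-yl]-4-oxocyclopent-2-en-1-yl acetate | CCCCC/C=C\CC1(OC(C)=O)C=C(Br)C(=O)C1CO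
F4 | step 4 | (1R,5R)-5-(acetoxymethyl)-3-bromo-1-[(2Z)-oct-2-en-1-yl]-4-oxocyclopent-2-en-1-yl acetate | CCCCC/C=C\C[C@]1(OC(C)=O)C=C(Br)C(=O)[C@@H]1COC(C)=O
F5 | step 3 | 3-bromo-2-(trimethylsilyl)furan | C[Si](C)(C)c1occc1Br
F6 | step 3 | 3-bromo-5-[(2Z)-oct-2-en-1-yl]-2-(trimethylsilyl)furan | CCCCC/C=C\Cc1cc(Br)c([Si](C)(C)C)o1
F7 | step 3 | 4-bromo-2-[(2Z)-oct-2-en-1-yl]furan | CCCCC/C=C\Cc1cc(Br)co1
F8 | step 10 | methyl (5E)-6-cupriohex-5-enoate (alkenylcopper) | COC(=O)CCC/C=C/[Cu]
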